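The data are calculated for substances that don't exist.

Late in oak and elm the flask stands still: from 0.833 h on, oak holds target near 59.0% and elm near 33.9%, with starting material still there. So read both runs this way: the solid reagent dissolves to partner, and partner and catalyst turn either starting material into target or second substrate into second product. The protic impurity quenches 5.00 mM of second substrate. Each run stops once the 0.110 M of solid reagent has been shared out.

| setting | oak | elm | west | north |
|---|---|---|---|---|
| starting material | 0.10 M | 0.10 M | 0.10 M | 0.10 M |
| second substrate | 0.26 M | 0.73 M | 0.600 M | 0.200 M |
| protic impurity | 5 mM | 5 mM | 5.00 mM | 5.00 mM |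
| solid reagent | 0.11 M | 0.11 M | 0.110 M | 0.110 M |
| catalyst | 0.10 mM | 0.10 mM | 0.10 mM | 0.10 mM |
| remark | run made earlier | run made earlier |  |  |
| time |  |  | 6.0 h | 6.0 h |

| run | time / h | starting material / % | target / % |
|---|---|---|---|
| oak | 0.417 | 45.3 | 55.5 |
| oak | 0.833 | 41.1 | 59.7 |
| oak | 1.33 | 41.7 | 59.0 |
| oak | 1.50 | 41.4 | 59.0 |
| oak | 2.00 | 42.1 | 59.0 |
| oak | 2.50 | 41.5 | 58.8 |
| oak | 3.00 | 39.6 | 58.5 |
| elm | 0.417 | 64.9 | 35.1 |
| elm | 0.833 | 66.5 | 32.3 |
| elm | 1.33 | 64.4 | 33.2 |
| elm | 1.50 | 64.9 | 34.2 |
| elm | 2.00 | 66.4 | 33.9 |
| elm | 2.50 | 64.6 | 35.0 |
| elm | 3.00 | 65.6 | 34.6 |

(standard deviation of a reading: 1 percentage point)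

- given per volume of solution although it is solid: solid reagent
- on the list of suspects stand: starting material + partner + catalyst -> catalyst + target; second substrate + protic impurity -> quenched substrate; second substrate + partner + catalyst -> catalyst + second product; solid reagent <-> partner
- at the start none of the solid reagent is in solution

- which of these there is most of at the end, counted by the starting material in it, west (target / starting material)
- which of these there is most of at the end, counted by the starting material in it, north (target / starting material)
- amount of the one of these that there is most of at the end, in percent of the starting material charged, west
- amount of the one of these that there is most of at the end, in percent of the starting material charged, north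

Turn the question round: what charge of second substrate leaves target and starting material level at the end?

Write A for starting material and E for second substrate beyond what the impurity takes. If both steps go with their substrate times partner times catalyst, divide one rate by the other and partner, catalyst and time drop out. A percent fall in E then comes with S times that percent fall in A:

ln(A at start / A at end) = S · ln(E at start / E at end)

S is the selectivity factor. The partner balance gives E at the end from the target reading, so your readings at 2.00 h give:

oak: S = 4.00
elm: S = 3.73
mean: S = 3.86

Level means A falls by a factor 2: 0.0500 M of partner goes to target and 0.0600 M to second product. Solving for the charge gives the level charge c*, the second substrate at which the two end equal: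

c* = 0.370 M

West's 0.600 M stands above c*, so starting material should lead there. North's 0.200 M stands below it, so target should lead there.

The forecast, from the same picture, “The starting material and second substrate compete for it”, solved the balance for amounts: starting material at 61% in west, target at 64.5% in north.

The flasks give starting material at 61.4% in west and target at 64.1% in north.

    starting material + partner + catalyst → catalyst + target (k = 13000 M⁻² min⁻¹)
    second substrate + protic impurity → quenched substrate (k = 3.10 M⁻¹ min⁻¹)
    second substrate + partner + catalyst → catalyst + second product (k = 3400 M⁻² min⁻¹)
    solid reagent ⇌ partner, rate k4*(cs4 - [partner]) while solid is left; crystals form when [partner] > cs4 (solubility = 0.0530 M, k = 0.590 min⁻¹)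

West's target stands at 38.6% because of the step to second product: without that step, west gives 99.9%. With 0.600 M against c* of 0.370 M, west lies on the starting-material side, and its solid reagent is at 0% of charge at the end.

A neighbouring flask is west with 0.24 M of second substrate, below c*, so c* puts target ahead. Computed, target leads at 59.9%, and the recipe's crossing stands at 0.367 M.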